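## The problem

Meridianin F 11 is a flat, achiral biaryl: a 1H-indole joined through C3 to C4' of a 2-aminopyrimidine, with bromine on the neighbouring benzo carbons C5 and C6. With no stereocentre to set, the synthesis is decided by regiochemistry and functional-group tolerance. The vicinal dibromide is the first difficulty: electrophilic bromination of an indole attacks the pyrrole ring first and gives mixtures on the benzo ring unless C3 carries an acceptor, so the two halogens are best delivered on carbons that already hold them. The C3–C4' bond then has to be made beside two aryl C–Br bonds, which makes zerovalent palladium, organolithium reagents and hydrogenolysis unwelcome once the bromines are in place. The 2-amino group and the pyrimidine nitrogens are Lewis basic and should appear late, and the indole N–H with its electron-rich C2=C3 bond tolerates neither strong oxidants nor strong acid for long. The enabling feature is the local mirror symmetry of the benzo fragment H–C4, Br–C5, Br–C6, H–C7, which matches atom for atom C2 to C5 of 3,4-dibromothiophene 1,1-dioxide 2. C3a and C7a, the latter bearing N1, can then come from the double bond of the 2,3-dihydropyrrole 3, so the benzene ring can be grown onto the nitrogen ring by a [4+2] addition with no regiochemical choice.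

## Retrosynthesis

**Amino group last (11 ⇒ 10).** The C2'–N bond is cut first, giving 5,6-dibromo-3-(2-chloropyrimidin-4-yl)-1H-indole 10. Ammonia displaces a chloride flanked by both ring nitrogens, whereas the two C–Br bonds sit on an unactivated carbocycle and cannot compete. Cutting here, rather than carrying the amine through, means no earlier step has to tolerate a free aminopyrimidine. The precursor differs from the target by one atom exchange. The forward reaction only has to be forced hard enough to overcome the donor effect of the indol-3-yl group.

**Biaryl bond (10 ⇒ 8 + 9).** The C3–C4' bond is cut to 5,6-dibromo-1H-indole 8 and 2,4-dichloropyrimidine 9. A cross-coupling through a C3-metallated partner would make the same bond but would expose both aryl bromides to zerovalent palladium. Building the pyrimidine ring on a C3 acyl group would cost three or four steps. The Friedel–Crafts-type substitution uses the innate nucleophilicity of indole C3 and the higher electrophilicity of C4 over C2 in 9, and needs no metal that inserts into C–Br. The forward step must select C4 of 9 and C3 (not N1) of 8.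

**Oxidation level and nitrogen protection (8 ⇒ 7 ⇒ 6).** The indole 8 is traced to 5,6-dibromoindoline 7 and its tert-butyl carbamate 6. This retrosynthetic reduction is deliberate: a pyrrole C2=C3 bond is a poor dienophile, whereas the isolated enamide bond of a 2,3-dihydropyrrole is a good one. The benzene ring is therefore built at the indoline oxidation level. The forward steps are carbamate acidolysis and dehydrogenation of the five-membered ring, both routine.

**Benzene ring (6 ⇒ 2 + 3).** Two bonds of the carbocycle are cut, C3a–C4 and C7–C7a. Returning two hydrogens to C3a and C7a of 6 gives the cis-fused diene 5, and bridging C4 and C7 of 5 with SO2 gives the bridged sulfone 4. Compound 4 is the Diels–Alder adduct of the dioxide 2 and tert-butyl 2,3-dihydro-1H-pyrrole-1-carboxylate 3. Cuts that keep a preformed benzene ring either demand regioselective dibromination or start from a benzene that already carries both bromines and two further handles, which itself needs several steps. Here one partner is commercial, the other is one step from a commercial thiophene, and the symmetric diene removes regiochemistry. The forward reaction asks for three things in one flask: cross-cycloaddition faster than diene dimerisation, loss of SO2, and dehydrogenation of 5 faster than its ring-opening by β-elimination of the carbamate nitrogen.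

**Diene (2 ⇒ 1).** The two S–O bonds of 2 are cut, leading to commercial 3,4-dibromothiophene 1. The forward oxidation needs a strong peracid because the sulfur of a dibrominated aromatic thiophene is a poor nucleophile.

## Roads not taken

Alternative 1: Larock heteroannulation. The cut runs through N1–C2 and C3–C3a and leads to 4,5-dibromo-2-iodoaniline A1 and 4-[(trimethylsilyl)ethynyl]pyrimidin-2-amine A2. In the forward key step, Pd(OAc)2 catalysis would join the iodoaniline A1 and the alkyne A2. Oxidative addition into the C–I bond of A1, carbopalladation that places the bulky silyl group at C2 and the pyrimidine at C3, and C–N reductive elimination would give 4-[5,6-dibromo-2-(trimethylsilyl)-1H-indol-3-yl]pyrimidin-2-amine A3; protodesilylation of A3 would then give 11. The merits are real: the pyrrole ring and the biaryl bond arise in one convergent event, the aminopyrimidine arrives complete, and the sequence is probably two steps shorter than the plan adopted here, so in convergence and step count this road is better. Its weak points lie in chemoselectivity. Zerovalent palladium must insert into the C–I bond of A1 and leave two C–Br bonds alone at annulation temperature, A3 still carries both bromides and can re-enter the catalytic cycle, and the free aminopyrimidine of A2 can bind divalent palladium and slow turnover. What the adopted plan sets against the shorter count is that no transition metal ever meets a C–Br bond, and that the halogen pattern is fixed by the atoms of the diene rather than by relative rates of oxidative addition.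

Alternative 2: Bergman cycloaromatization. The cut is the C5–C6 bond and leads to methyl 4,5-bis(bromoethynyl)-1-tosyl-1H-pyrrole-2-carboxylate A4. In the forward key step, heating A4 with a hydrogen-atom donor would join the two bromoalkyne termini, close the benzene ring as a 1,4-diradical and give methyl 5,6-dibromo-1-tosyl-1H-indole-2-carboxylate A5. Like the adopted plan, it brings both bromines in on carbons that already carry them, so no aromatic bromination is needed. The weak points are several. An enediyne fused to a five-membered ring holds its alkyne termini far apart and should cyclise only at high temperature, where bromoalkynes and aryl C–Br bonds are both exposed to radical chain reduction. A4 itself needs a multistep build that includes a double alkynylation and bromination of both alkyne termini. After A5, the ester and the tosyl group must be removed to reach 8 before the pyrimidine can be attached. The adopted plan applies the same logic at about 80 °C from two simple partners and reaches 8 in four steps; this road is better in no respect that matters for 11.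

Alternative 3: Dibromobenzyne annulation. The cut runs through N1–C7a and C3–C3a and leads to 4,5-dibromo-2-(trimethylsilyl)phenyl trifluoromethanesulfonate A6 and 4-methyl-N-{2-[2-(methylsulfanyl)pyrimidin-4-yl]-2-oxoethyl}benzenesulfonamide A7. In the forward key step, fluoride would release the symmetric aryne from A6, the sulfonamide nitrogen of A7 would add, the aryl anion would close onto the ketone, and acid-promoted loss of water in the same flask would give 5,6-dibromo-3-[2-(methylsulfanyl)pyrimidin-4-yl]-1-tosyl-1H-indole A8. The aryne is symmetric, the conditions spare aryl bromides, and the pyrrole ring and the C3 substituent are installed together; that is more convergent than the adopted plan, which needs a separate heteroarylation. Against this, neither A6 nor A7 is purchasable, and making A6 involves halogen–metal exchange on a ring that carries extra bromines. The acidic α-protons of A7 can quench the aryl anion before it reaches the carbonyl, giving N-arylation without ring closure, and A8 still needs sulfide oxidation, ammonia displacement and detosylation. What the adopted plan sets against the higher convergence is three commercial inputs and a shorter overall count, at the price of a more linear end game.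

Key step: step 2

Assumption: 1, 3 and 9 are purchased. The transient intermediates 4 and 5 are racemic and the endo/exo orientation of 4 is left open, because every stereocentre is destroyed in the same flask.

## Route

Step 1
Reactants: 1 3,4-dibromothiophene
Product: 2 3,4-dibromothiophene 1,1-dioxide
Conditions: urea·H2O2, (CF3CO)2O, MeCN/CH2Cl2, 0 °C to rt
Reagents that add atoms: trifluoroperacetic acid, O=C(OO)C(F)(F)F, formed in the flask from urea–hydrogen peroxide, NC(N)=O.OO, and trifluoroacetic anhydride, O=C(OC(=O)C(F)(F)F)C(F)(F)F
Why: Electrophilic oxygen transfer from a peracid to sulfur (sulfide to sulfone oxidation); trifluoroperacetic acid is strong enough for the electron-poor thiophene, and the non-aromatic S-oxide is oxidised faster than 1, so it should not accumulate. The 3,4-dihalogenated dioxide should be isolable, is expected to dimerise only slowly, and should be used soon after isolation.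

Step 2
Reactants: 2 3,4-dibromothiophene 1,1-dioxide; 3 tert-butyl 2,3-dihydro-1H-pyrrole-1-carboxylate
Product: 6 tert-butyl 5,6-dibromoindoline-1-carboxylate, via bridged sulfone cycloadduct 4 (not isolated), via cis-fused cyclohexadiene 5 (not isolated)
Conditions: PhMe, solid NaHCO3, 80 °C, Ar sweep, twofold excess of 3; then DDQ (enough to cover surplus 3), rt
Reagents that add atoms: none
Why: Diels–Alder reaction with inverse electron demand: the non-aromatic, electron-poor diene of 2 (C2=C3–C4=C5) adds suprafacially across the electron-rich enamide bond of 3 and forms C3a–C4 and C7–C7a together, closing the six-membered carbocycle by an intermolecular [4+2] annulation to give the bridged sulfone 4. At the reaction temperature 4 should lose SO2 by a thermally allowed cheletropic extrusion, which re-forms a diene and gives the cis-fused 5,6-dibromocyclohexa-1,3-diene 5. DDQ then removes hydride from C7a–H, which is allylic and α to the carbamate nitrogen, and the resulting arenium ion loses the C3a proton, so the benzene ring of 6 is completed by oxidation. The closest known reaction type is the cycloaddition–SO2 extrusion of 3,4-dihalo- and tetrahalothiophene 1,1-dioxides with alkenes, enol ethers and quinones, followed by dehydrogenation; the enecarbamate 3 is an electron-rich alkene of the same polarity, so the step applies this known reaction to a new molecule. The stereocentres of 4 (C3a, C4, C7, C7a) and 5 (C3a, C7a) are set only by suprafacial addition to the cis alkene, which enforces the cis ring fusion, and all of them vanish on aromatisation, so endo/exo selectivity is of no consequence and 6 is achiral. No regioselectivity is required because 2 is mirror-symmetric and both orientations give the same adduct. Two selectivities are required: cross-addition must beat self-dimerisation of 2, which the excess of 3 and the matched frontier orbitals (HOMO of 3, LUMO of 2) should secure, and dehydrogenation must beat ring-opening β-elimination of N1 from C7a, which the poor leaving-group ability of the carbamate, the buffered neutral medium and the addition of DDQ at room temperature as soon as 2 is consumed should secure.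

Step 3
Reactants: 6 tert-butyl 5,6-dibromoindoline-1-carboxylate
Product: 7 5,6-dibromoindoline
Conditions: CF3CO2H, CH2Cl2, 0 °C to rt; aq NaHCO3 work-up
Reagents that add atoms: none
Why: Acidolysis of a tert-butyl carbamate: loss of the tert-butyl cation as 2-methylpropene and decarboxylation of the carbamic acid. Aryl bromides and the indoline ring are inert to trifluoroacetic acid, and basic work-up should give the free amine.

Step 4
Reactants: 7 5,6-dibromoindoline
Product: 8 5,6-dibromo-1H-indole
Conditions: MnO2 (activated), CH2Cl2, rt
Reagents that add atoms: none
Why: MnO2 dehydrogenation of an indoline to the indole, driven by aromatisation of the pyrrole ring. The C–Br bonds are untouched, and the electron-poor dibromoindole should resist further oxidation.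

Step 5
Reactants: 8 5,6-dibromo-1H-indole; 9 2,4-dichloropyrimidine
Product: 10 5,6-dibromo-3-(2-chloropyrimidin-4-yl)-1H-indole
Conditions: AlCl3, ClCH2CH2Cl, 80 °C
Reagents that add atoms: none
Why: Friedel–Crafts-type heteroarylation: indole C3, its most nucleophilic carbon, attacks C4 of the AlCl3-activated pyrimidine, the more electrophilic of the two chlorinated positions, and chloride is lost (addition–elimination). This is an established way to make 3-(2-chloropyrimidin-4-yl)indoles from N–H indoles; the bromines lower the rate but not the site of attack.

Step 6
Reactants: 10 5,6-dibromo-3-(2-chloropyrimidin-4-yl)-1H-indole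
Product: 11 meridianin F, 4-(5,6-dibromo-1H-indol-3-yl)pyrimidin-2-amine
Conditions: NH3, i-PrOH, sealed tube, 120 °C
Reagents that add atoms: ammonia, N
Why: Nucleophilic aromatic substitution (SNAr) at C2' of the pyrimidine, where the anionic adduct is stabilised by both ring nitrogens. The C–Br bonds on the carbocycle are not activated for addition–elimination and should survive; heating in a sealed tube compensates for the donor effect of the indol-3-yl group.

## Compound list

1 | 3,4-dibromothiophene | Brc1cscc1Br | starting material
2 | 3,4-dibromothiophene 1,1-dioxide | O=S1(=O)C=C(Br)C(Br)=C1 | intermediate
3 | tert-butyl 2,3-dihydro-1H-pyrrole-1-carboxylate | CC(C)(C)OC(=O)N1CCC=C1 | starting material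
4 | tert-butyl 5,6-dibromo-2,3,3a,4,7,7a-hexahydro-1H-4,7-epithioindole-1-carboxylate 8,8-dioxide (3a,7a-cis, racemic, bridge orientation left open) | CC(C)(C)OC(=O)N1CC[C@@H]2C3C(Br)=C(Br)C([C@@H]21)S3(=O)=O | intermediate
5 | tert-butyl cis-5,6-dibromo-2,3,3a,7a-tetrahydro-1H-indole-1-carboxylate (racemic) | CC(C)(C)OC(=O)N1CC[C@@H]2C=C(Br)C(Br)=C[C@@H]21 | intermediate
6 | tert-butyl 5,6-dibromoindoline-1-carboxylate | CC(C)(C)OC(=O)N1CCc2cc(Br)c(Br)cc21 | intermediate
7 | 5,6-dibromoindoline | Brc1cc2c(cc1Br)NCC2 | intermediate
8 | 5,6-dibromo-1H-indole | Brc1cc2cc[nH]c2cc1Br | intermediate
9 | 2,4-dichloropyrimidine | Clc1ccnc(Cl)n1 | starting material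
10 | 5,6-dibromo-3-(2-chloropyrimidin-4-yl)-1H-indole | Clc1nccc(-c2c[nH]c3cc(Br)c(Br)cc23)n1 | intermediate
11 | meridianin F, 4-(5,6-dibromo-1H-indol-3-yl)pyrimidin-2-amine | Nc1nccc(-c2c[nH]c3cc(Br)c(Br)cc23)n1 | target

## Step count and risks

Total step count: 6. Longest linear sequence: 6 steps (1 to 2 to 6 to 7 to 8 to 10 to 11); 3 and 9 enter as purchased materials.

**Step 2 (key step).** Four processes could divert it:
- self-dimerisation of 2, if the enecarbamate is a slower partner than the enol ethers and alkenes on which the reaction type rests;
- ring-opening β-elimination of the carbamate nitrogen from C7a of 5, which aromatises the ring but destroys the pyrroline;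
- on prolonged heating, sigmatropic hydrogen migration in 5 followed by loss of HBr, which would strip one bromine;
- consumption of DDQ by surplus 3.

Fallback: give up ring construction and place the bromines by directed electrophilic substitution, a sequence of known steps. It uses none of compounds 1 to 3. In place of compound 1 it sets out from commercial methyl 1H-indole-3-carboxylate F1, whose C3 ester deactivates the pyrrole ring and steers bromination to C5 and C6. Treatment with Br2 in acetic acid should give methyl 5,6-dibromo-1H-indole-3-carboxylate F2. Saponification with NaOH in aqueous methanol should give 5,6-dibromo-1H-indole-3-carboxylic acid F3, which loses CO2 on heating. The fallback comes back to the route at compound 8, so steps 5 and 6 are unchanged.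

**Step 5.** The two bromines reduce the nucleophilicity of C3, so conversion may stall. Forcing the reaction invites substitution at C2 of the pyrimidine, arylation at N1, or Lewis-acid-induced oligomerisation of the indole.

Fallback: build the pyrimidine ring on the indole instead of attaching it. It sets out from compound 8. C3 acetylation with acetyl chloride and Et2AlCl in CH2Cl2 at 0 °C should give 1-(5,6-dibromo-1H-indol-3-yl)ethanone F4. N-sulfonylation with tosyl chloride, Et3N and DMAP should give 1-[5,6-dibromo-1-(4-methylbenzenesulfonyl)-1H-indol-3-yl]ethanone F5. Condensation with N,N-dimethylformamide dimethyl acetal in DMF at 110 °C should give (E)-1-[5,6-dibromo-1-(4-methylbenzenesulfonyl)-1H-indol-3-yl]-3-(dimethylamino)prop-2-en-1-one F6. Heating F6 with guanidine hydrochloride and K2CO3 in 2-methoxyethanol should close the 2-aminopyrimidine and cleave the sulfonamide in the same operation. The fallback comes back to the route at compound 11 and makes step 6 unnecessary.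

**Step 6.** Displacement may be sluggish because the indol-3-yl group feeds electron density into the pyrimidine. Under more forcing conditions, solvolysis of the chloride to the pyrimidinone or alkoxypyrimidine could compete.

Fallback: use a more nucleophilic, removable amine. It sets out from compound 10. Heating with 2,4-dimethoxybenzylamine and i-Pr2NEt in n-butanol at 120 °C should give 4-(5,6-dibromo-1H-indol-3-yl)-N-(2,4-dimethoxybenzyl)pyrimidin-2-amine F7. Trifluoroacetic acid with triethylsilane as cation trap should then cleave the benzyl group. The fallback comes back to the route at compound 11.

## Further compounds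

F1 | step 2 | methyl 1H-indole-3-carboxylate | COC(=O)c1c[nH]c2ccccc12
F2 | step 2 | methyl 5,6-dibromo-1H-indole-3-carboxylate | COC(=O)c1c[nH]c2cc(Br)c(Br)cc12
F3 | step 2 | 5,6-dibromo-1H-indole-3-carboxylic acid | O=C(O)c1c[nH]c2cc(Br)c(Br)cc12
F4 | step 5 | 1-(5,6-dibromo-1H-indol-3-yl)ethanone | CC(=O)c1c[nH]c2cc(Br)c(Br)cc12
F5 | step 5 | 1-[5,6-dibromo-1-(4-methylbenzenesulfonyl)-1H-indol-3-yl]ethanone | CC(=O)c1cn(S(=O)(=O)c2ccc(C)cc2)c2cc(Br)c(Br)cc12
F6 | step 5 | (E)-1-[5,6-dibromo-1-(4-methylbenzenesulfonyl)-1H-indol-3-yl]-3-(dimethylamino)prop-2-en-1-one | CN(C)/C=C/C(=O)c1cn(S(=O)(=O)c2ccc(C)cc2)c2cc(Br)c(Br)cc12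
F7 | step 6 | 4-(5,6-dibromo-1H-indol-3-yl)-N-(2,4-dimethoxybenzyl)pyrimidin-2-amine | COc1ccc(CNc2nccc(-c3c[nH]c4cc(Br)c(Br)cc34)n2)c(OC)c1
A1 | alternative 1 | 4,5-dibromo-2-iodoaniline | Nc1cc(Br)c(Br)cc1I
A2 | alternative 1 | 4-[(trimethylsilyl)ethynyl]pyrimidin-2-amine | C[Si](C)(C)C#Cc1ccnc(N)n1
A3 | alternative 1 | 4-[5,6-dibromo-2-(trimethylsilyl)-1H-indol-3-yl]pyrimidin-2-amine | C[Si](C)(C)c1[nH]c2cc(Br)c(Br)cc2c1-c1ccnc(N)n1
A4 | alternative 2 | methyl 4,5-bis(bromoethynyl)-1-tosyl-1H-pyrrole-2-carboxylate | COC(=O)c1cc(C#CBr)c(C#CBr)n1S(=O)(=O)c1ccc(C)cc1
A5 | alternative 2 | methyl 5,6-dibromo-1-tosyl-1H-indole-2-carboxylate | COC(=O)c1cc2cc(Br)c(Br)cc2n1S(=O)(=O)c1ccc(C)cc1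
A6 | alternative 3 | 4,5-dibromo-2-(trimethylsilyl)phenyl trifluoromethanesulfonate | C[Si](C)(C)c1cc(Br)c(Br)cc1OS(=O)(=O)C(F)(F)F
A7 | alternative 3 | 4-methyl-N-{2-[2-(methylsulfanyl)pyrimidin-4-yl]-2-oxoethyl}benzenesulfonamide | CSc1nccc(C(=O)CNS(=O)(=O)c2ccc(C)cc2)n1
A8 | alternative 3 | 5,6-dibromo-3-[2-(methylsulfanyl)pyrimidin-4-yl]-1-tosyl-1H-indole | CSc1nccc(-c2cn(S(=O)(=O)c3ccc(C)cc3)c3cc(Br)c(Br)cc23)n1
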